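**Plan**
1. Retrosynthesis first cuts the acyl C–C bond between the ketone carbonyl and the decamethylene tether, giving an O-silyl N-acetyl-L-serine Weinreb amide and a 10-(furyl)decyl Grignard reagent.
2. The furan is then cut at C3–C4 and at O1–C5, the two bonds made by one gold(I) propargyl Claisen/heterocyclisation cascade of a propargyl vinyl ether. That ether is cut at its enol C–O bond (carbinol + ethyl hex-2-ynoate) and at the carbinol C–C bond (10-chlorodecanal + propynyl Grignard).
3. Enabling feature: the fully substituted furan ring. C4-methyl, C4, C5 and the first side-chain CH2 are a but-2-ynyl carbinol, joined through O1 to C2(propyl)=C3, the enol of a 3-oxohexanoate. The C3 methyl is carried as CO2Et so that the rearranged intermediate is an enolisable β-keto ester.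
4. Forward order: chain aldehyde → propargylic alcohol → β-alkoxyacrylate → furan (the only ring, step 4) → ester reduced to methyl → Grignard union with the serine amide → desilylation.
5. Stereochemistry: the single (S) centre comes from L-serine and is guarded by N-magnesiation in both organomagnesium steps. The racemic carbinol centre and the enol ether geometry disappear in the furan.

Key step: step 4

Remark: [C@H] in the target corresponds to (S), the spatial arrangement of L-serine, so no inversion is needed.
Remark: the tether end is carried as a primary chloride, the direct Grignard precursor, so the electron-rich furan never meets borane/peroxide or iodination reagents.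
Remark: 4, 6 and 7 are racemic or stereoisomeric mixtures at elements that are erased in step 4.

**Step 1**
Reactants: 1 10-chlorodecan-1-ol
Product: 2 10-chlorodecanal
Conditions: TEMPO (10 mol%), PhI(OAc)2 (1.1 equiv), CH2Cl2, rt
Reagents that add atoms: none
Why: Oxoammonium (TEMPO/PhI(OAc)2) oxidation of a primary alcohol should stop at the aldehyde and leave the primary alkyl chloride untouched.

**Step 2**
Reactants: 2 10-chlorodecanal; 3 prop-1-yn-1-ylmagnesium bromide
Product: 4 13-chlorotridec-2-yn-4-ol (racemic)
Conditions: THF, −78 → 0 °C; aq. NH4Cl
Reagents that add atoms: none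
Why: Grignard 1,2-addition of the alkynyl nucleophile to the aldehyde is far faster than attack on the primary chloride at low temperature, and the new carbinol centre is left racemic because it is erased in step 4.

**Step 3**
Reactants: 4 13-chlorotridec-2-yn-4-ol (racemic); 5 ethyl hex-2-ynoate
Product: 6 ethyl (2E)-3-[(13-chlorotridec-2-yn-4-yl)oxy]hex-2-enoate (racemic)
Conditions: PBu3 (20 mol%), 5 (1.3 equiv), CH2Cl2, 0 °C → rt
Reagents that add atoms: none
Why: Phosphine-catalysed oxa-Michael addition of an alcohol to a 2-alkynoate, in which PBu3 adds to the ynoate, the zwitterion deprotonates the alcohol and the alkoxide adds at the β-carbon with loss of phosphine, should give the β-alkoxyacrylate mainly as the E isomer, whose geometry is irrelevant later.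

**Step 4**
Reactants: 6 ethyl (2E)-3-[(13-chlorotridec-2-yn-4-yl)oxy]hex-2-enoate (racemic)
Product: 8 ethyl 5-(10-chlorodecyl)-4-methyl-2-propylfuran-3-carboxylate, via allenyl keto ester 7 (not isolated)
Conditions: Ph3PAuCl (2 mol%), AgBF4 (2 mol%), dry CH2Cl2, rt
Reagents that add atoms: none
Why: Cationic gold(I) coordinates the alkyne of 6, the nucleophilic α-carbon of the β-alkoxyacrylate attacks the methyl-bearing alkyne carbon (6-endo-dig) and the resulting oxonium fragments at the propargylic C–O bond, completing a formal [3,3] propargyl Claisen shift that forges the future C3–C4 bond and gives allenyl β-keto ester 7. Gold then activates the allene of the enolised keto ester, the ketone oxygen adds to the central allene carbon in a 5-exo-dig closure (O1–C5 bond), and protodeauration with tautomerisation delivers the aromatic furan, the former carbinol carbon becoming the first CH2 of the side chain. The closest known reaction type is the gold(I)-catalysed propargyl Claisen rearrangement/heterocyclisation of 3-(propargyloxy)acrylates to tri- and tetrasubstituted furan-3-carboxylates, a class to which 6 belongs. No stereocentre is created: the racemic propargylic centre, the enol ether geometry and the transient allene axis are all erased on aromatisation. The step needs O-cyclisation at the central allene carbon to win over 6-endo closure or dienone formation, and the ester secures this by making 7 an enolisable 1,3-dicarbonyl whose ketone enol oxygen is the internal nucleophile and whose furan is the thermodynamic sink; the ester also makes the enol ether of 6 robust towards adventitious acid. The primary alkyl chloride is inert to the π-acid catalyst.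

**Step 5**
Reactants: 8 ethyl 5-(10-chlorodecyl)-4-methyl-2-propylfuran-3-carboxylate
Product: 9 [5-(10-chlorodecyl)-4-methyl-2-propylfuran-3-yl]methanol
Conditions: DIBAL-H (2.5 equiv), CH2Cl2, −78 → 0 °C; aq. Rochelle salt
Reagents that add atoms: none
Why: Hydride reduction of the ester with DIBAL-H should give the primary alcohol without touching the alkyl chloride or the furan, and the neutral tartrate work-up spares the acid-labile furylmethanol.

**Step 6**
Reactants: 9 [5-(10-chlorodecyl)-4-methyl-2-propylfuran-3-yl]methanol
Product: 10 2-(10-chlorodecyl)-3,4-dimethyl-5-propylfuran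
Conditions: Et3SiH (3 equiv), TFA (2 equiv), CH2Cl2, −40 → 0 °C; aq. NaHCO3
Reagents that add atoms: none
Why: Ionic hydrogenation (deoxygenation): acid ionises the furylmethanol to a cation stabilised through C2 by the ring oxygen, hydride transfer from the silane to the exocyclic carbon restores the aromatic ring as the 3-methylfuran, and the fully substituted ring leaves no free position for Friedel–Crafts self-condensation.

**Step 7**
Reactants: 11 N-acetyl-L-serine methyl ester
Product: 12 methyl N-acetyl-O-(tert-butyldimethylsilyl)-L-serinate
Conditions: TBSCl (1.2 equiv), imidazole (2.5 equiv), DMF, 0 °C → rt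
Reagents that add atoms: tert-butyldimethylsilyl chloride, CC(C)(C)[Si](C)(C)Cl
Why: Imidazole-promoted silyl ether formation at the primary hydroxyl is non-epimerising and leaves the (S) centre untouched.

**Step 8**
Reactants: 12 methyl N-acetyl-O-(tert-butyldimethylsilyl)-L-serinate
Product: 14 N-[(2S)-3-[(tert-butyldimethylsilyl)oxy]-1-[methoxy(methyl)amino]-1-oxopropan-2-yl]acetamide, via N-chloromagnesio ester 13 (not isolated)
Conditions: MeNHOMe·HCl (1.6 equiv), i-PrMgCl (4.5 equiv), THF, −20 → 0 °C; aq. NH4Cl
Reagents that add atoms: N,O-dimethylhydroxylamine hydrochloride, CNOC.Cl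
Why: Weinreb amide formation by direct aminolysis of the methyl ester with the chloromagnesium amide made in the flask, in which the excess base first magnesiates the acetamide N–H so the α-hydrogen is shielded and, with no carboxyl activation and hence no oxazolone, the (S) centre should be retained.

**Step 9**
Reactants: 10 2-(10-chlorodecyl)-3,4-dimethyl-5-propylfuran; 14 N-[(2S)-3-[(tert-butyldimethylsilyl)oxy]-1-[methoxy(methyl)amino]-1-oxopropan-2-yl]acetamide
Product: 17 N-[(2S)-1-[(tert-butyldimethylsilyl)oxy]-13-(3,4-dimethyl-5-propylfuran-2-yl)-3-oxotridecan-2-yl]acetamide, via furyldecylmagnesium chloride 15 (not isolated), via N-chloromagnesio Weinreb amide 16 (not isolated)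
Conditions: (a) 10, Mg turnings (cat. I2), THF, 65 °C; (b) 14 (1.5 equiv), i-PrMgCl (1.5 equiv), THF, −20 °C; add (a), −20 °C → rt; aq. NH4Cl, 0 °C
Reagents that add atoms: none
Why: Weinreb ketone synthesis: the primary alkyl Grignard reagent adds once to the N-methoxy-N-methylamide and the magnesium chelate releases the ketone only on quench, while prior N-magnesiation of the acetamide prevents both protonation of the Grignard reagent and α-deprotonation, so the (S) centre is carried over unchanged.

**Step 10**
Reactants: 17 N-[(2S)-1-[(tert-butyldimethylsilyl)oxy]-13-(3,4-dimethyl-5-propylfuran-2-yl)-3-oxotridecan-2-yl]acetamide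
Product: 18 N-[(2S)-13-(3,4-dimethyl-5-propylfuran-2-yl)-1-hydroxy-3-oxotridecan-2-yl]acetamide (CNP0315214.1)
Conditions: HF·pyridine, pyridine, THF, 0 °C → rt
Reagents that add atoms: none
Why: Fluoride-mediated desilylation of the primary TBS ether under pyridine-buffered, weakly acidic conditions should neither enolise the α-acetamido ketone (no epimerisation, no β-elimination) nor open the furan.

**Compound list**
1 | 10-chlorodecan-1-ol | OCCCCCCCCCCCl | starting material
2 | 10-chlorodecanal | O=CCCCCCCCCCCl | intermediate
3 | prop-1-yn-1-ylmagnesium bromide | CC#C[Mg]Br | starting material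
4 | 13-chlorotridec-2-yn-4-ol (racemic) | CC#CC(O)CCCCCCCCCCl | intermediate
5 | ethyl hex-2-ynoate | CCCC#CC(=O)OCC | starting material
6 | ethyl (2E)-3-[(13-chlorotridec-2-yn-4-yl)oxy]hex-2-enoate (racemic) | CCC/C(=C\C(=O)OCC)OC(C#CC)CCCCCCCCCCl | intermediate
7 | ethyl 2-(13-chlorotrideca-2,3-dien-2-yl)-3-oxohexanoate (stereoisomer mixture) | CCCC(=O)C(C(=O)OCC)C(C)=C=CCCCCCCCCCCl | intermediate (not isolated)
8 | ethyl 5-(10-chlorodecyl)-4-methyl-2-propylfuran-3-carboxylate | CCCc1oc(CCCCCCCCCCCl)c(C)c1C(=O)OCC | intermediate
9 | [5-(10-chlorodecyl)-4-methyl-2-propylfuran-3-yl]methanol | CCCc1oc(CCCCCCCCCCCl)c(C)c1CO | intermediate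
10 | 2-(10-chlorodecyl)-3,4-dimethyl-5-propylfuran | CCCc1oc(CCCCCCCCCCCl)c(C)c1C | intermediate
11 | N-acetyl-L-serine methyl ester | CC(=O)N[C@@H](CO)C(=O)OC | starting material
12 | methyl N-acetyl-O-(tert-butyldimethylsilyl)-L-serinate | CC(=O)N[C@@H](CO[Si](C)(C)C(C)(C)C)C(=O)OC | intermediate
13 | methyl N-acetyl-N-(chloromagnesio)-O-(tert-butyldimethylsilyl)-L-serinate | CC(=O)N([Mg]Cl)[C@@H](CO[Si](C)(C)C(C)(C)C)C(=O)OC | intermediate (not isolated)
14 | N-[(2S)-3-[(tert-butyldimethylsilyl)oxy]-1-[methoxy(methyl)amino]-1-oxopropan-2-yl]acetamide | CC(=O)N[C@@H](CO[Si](C)(C)C(C)(C)C)C(=O)N(C)OC | intermediate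
15 | [10-(3,4-dimethyl-5-propylfuran-2-yl)decyl]magnesium chloride | CCCc1oc(CCCCCCCCCC[Mg]Cl)c(C)c1C | intermediate (not isolated)
16 | N-[(2S)-3-[(tert-butyldimethylsilyl)oxy]-1-[methoxy(methyl)amino]-1-oxopropan-2-yl]-N-(chloromagnesio)acetamide | CC(=O)N([Mg]Cl)[C@@H](CO[Si](C)(C)C(C)(C)C)C(=O)N(C)OC | intermediate (not isolated)
17 | N-[(2S)-1-[(tert-butyldimethylsilyl)oxy]-13-(3,4-dimethyl-5-propylfuran-2-yl)-3-oxotridecan-2-yl]acetamide | CCCc1oc(CCCCCCCCCCC(=O)[C@H](CO[Si](C)(C)C(C)(C)C)NC(C)=O)c(C)c1C | intermediate
18 | N-[(2S)-13-(3,4-dimethyl-5-propylfuran-2-yl)-1-hydroxy-3-oxotridecan-2-yl]acetamide | CCCc1oc(CCCCCCCCCCC(=O)[C@H](CO)NC(C)=O)c(C)c1C | target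

**Total step count:** 10
**Longest linear sequence:** 8 steps (1–6, 9, 10); the serine branch (steps 7, 8) joins in step 9.

**Steps most likely to fail**

Step 6. Under the acid the electron-rich tetraalkylfuran may be protonated on the ring in competition with ionisation of the carbinol, leading to over-reduction or oligomerisation. The fallback avoids acid. It sets out from 9, which is sulfated with SO3·pyridine in THF at 0 °C to pyridinium [5-(10-chlorodecyl)-4-methyl-2-propylfuran-3-yl]methyl sulfate F1. LiAlH4 is then added to the same flask at 0 °C and displaces the activated sulfate by hydride, while the primary chloride should be reduced much more slowly at this temperature. The fallback returns to the route at 10.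

Step 9. Magnesium insertion into the primary chloride may be slow and accompanied by Wurtz-type homocoupling, or addition to the anionic N-magnesiated Weinreb amide may lag so that the organometallic is merely protonated on quench. The fallback replaces the polar addition by a palladium-catalysed acyl cross-coupling (Fukuyama coupling). It sets out from 10 and 12. Finkelstein exchange of 10 (NaI, acetone, reflux) gives 2-(10-iododecyl)-3,4-dimethyl-5-propylfuran F2, and zinc insertion (activated Zn dust, THF/DMA, 40 °C) gives [10-(3,4-dimethyl-5-propylfuran-2-yl)decyl]zinc iodide F3. In parallel 12 is converted with AlMe3/EtSH in CH2Cl2 into S-ethyl (2S)-2-acetamido-3-[(tert-butyldimethylsilyl)oxy]propanethioate F4. F3 and F4 are coupled with PdCl2(PPh3)2 (5 mol%) in toluene/THF at rt; these near-neutral conditions tolerate the amide N–H and should not epimerise the α-centre. The fallback returns to the route at 17.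

Step 3. Conjugate addition of the hindered secondary alcohol may be slow, so that the phosphine instead isomerises the ynoate to allenoate or dienoate. The fallback builds the enol ether by addition–elimination. It sets out from 5 and 4. Hydrochlorination of 5 (LiCl, AcOH, 70 °C) gives ethyl (2Z)-3-chlorohex-2-enoate F5. The sodium alkoxide of 4 (NaH, THF, 0 °C) then adds at the β-carbon and expels chloride, and the fallback returns to the route at 6.

**Further compounds**
F1 | step 6 | pyridinium [5-(10-chlorodecyl)-4-methyl-2-propylfuran-3-yl]methyl sulfate | CCCc1oc(CCCCCCCCCCCl)c(C)c1COS(=O)(=O)[O-].c1cc[nH+]cc1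
F2 | step 9 | 2-(10-iododecyl)-3,4-dimethyl-5-propylfuran | CCCc1oc(CCCCCCCCCCI)c(C)c1C
F3 | step 9 | [10-(3,4-dimethyl-5-propylfuran-2-yl)decyl]zinc iodide | CCCc1oc(CCCCCCCCCC[Zn]I)c(C)c1C
F4 | step 9 | S-ethyl (2S)-2-acetamido-3-[(tert-butyldimethylsilyl)oxy]propanethioate | CCSC(=O)[C@H](CO[Si](C)(C)C(C)(C)C)NC(C)=O
F5 | step 3 | ethyl (2Z)-3-chlorohex-2-enoate | CCC/C(Cl)=C/C(=O)OCC
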